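**Plan**

1. Locants (xanthane numbering): seven-membered ring C1 (tertiary carbinol carrying the crotonyl group C2–C4/C15), C5 (OAng), C6 (lactone O), C7, C8, C9 (OH), C10 (CH3); lactone carbons C11–C13.
2. Retrosynthesis: remove the angelate, cut C2–C3 and the C11=C13 methylene, open the lactone/C5–OH pair back to a C5=C6 alkene and take C9–OH back to a ketone. What remains in the carbocycle, O=C9–C10–C1–C5=C6, is a γ,δ-unsaturated ketone, the retron of a Claisen shift; C10–C1 is therefore cut to a 2-ethylidene-5-alkenyl oxolane (O–C9–C8–C7–C6), which is opened to an acyclic alkynol.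
3. Forward: the chain C12–C11–C7(CH2C≡CCH3)–C6–C5=C1(Bpin)–C2 is built linearly (Evans alkylation, Weinreb ynone, conjugate borylation, CBS reduction). Gold closes the temporary oxolane, the [3,3] shift closes the carbocycle and moves oxygen from C6 to C9, and the boronic ester (placeholder for the C1 hydroxyl) is then oxidized.
4. Then C9 is reduced, C11 is methylenated, the C5=C6 alkene is epoxidized and opened by the C12 ester to the cis-fused α-methylene lactone, and the crotonyl and angelate groups are completed.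
5. Stereochemistry: C7 from the auxiliary; the sacrificial C6 carbinol from the CBS reduction; C1 and C10 by chirality transfer from C6 through the chair-like [3,3] transition state; C9 by C1–OH-directed hydride delivery; C5 and C6 by C2–OH-directed epoxidation and anti opening.

Key step: step 7

Remark: in step 6 the alkenyl group is assumed to act as the larger carbonyl substituent toward the oxazaborolidine; if the opposite holds, the (R)-catalyst is used instead.

**Route**

Step 1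
Reactants: 1 (4S)-4-benzyl-1,3-oxazolidin-2-one; 2 4-tert-butoxy-4-oxobutanoic acid
Product: 4 tert-butyl 4-[(4S)-4-benzyl-2-oxo-1,3-oxazolidin-3-yl]-4-oxobutanoate, via mixed pivalic anhydride 3 (not isolated)
Conditions: 2, PivCl, Et3N, THF, −20 °C; then LiCl, 1, −20 °C to rt
Reagents that add atoms: none
Why: N-acylation of the oxazolidinone by a mixed pivalic anhydride (LiCl/Et3N protocol) should be clean because the unhindered succinyl carbonyl of 3 is attacked in preference to the pivaloyl carbonyl; no stereocenter is formed.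

Step 2
Reactants: 4 tert-butyl 4-[(4S)-4-benzyl-2-oxo-1,3-oxazolidin-3-yl]-4-oxobutanoate; 5 1-bromobut-2-yne
Product: 7 tert-butyl (3S)-3-[(4S)-4-benzyl-2-oxo-1,3-oxazolidine-3-carbonyl]hept-5-ynoate, via sodium (Z)-enolate 6 (not isolated)
Conditions: NaHMDS, THF, −78 °C; then 5, −78 to −40 °C
Reagents that add atoms: none
Why: Evans asymmetric alkylation: the imide α-CH2 is the most acidic site, the chelated (Z)-enolate is alkylated by the propargylic bromide on the face away from the benzyl group, and this should set C7 as (S).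

Step 3
Reactants: 7 tert-butyl (3S)-3-[(4S)-4-benzyl-2-oxo-1,3-oxazolidine-3-carbonyl]hept-5-ynoate
Product: 8 tert-butyl (3S)-3-[methoxy(methyl)carbamoyl]hept-5-ynoate
Conditions: MeNH(OMe)·HCl, AlMe3, CH2Cl2, 0 °C to rt
Reagents that add atoms: N,O-dimethylhydroxylamine hydrochloride (CNOC.Cl)
Why: Aluminium amide transamination of the N-acyl oxazolidinone (Weinreb amide formation) frees the auxiliary under non-basic conditions that should leave the C7 center and the tert-butyl ester untouched.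

Step 4
Reactants: 8 tert-butyl (3S)-3-[methoxy(methyl)carbamoyl]hept-5-ynoate; 9 1-methoxy-4-[(prop-2-yn-1-yloxy)methyl]benzene
Product: 11 tert-butyl (3S)-3-(but-2-yn-1-yl)-7-[(4-methoxyphenyl)methoxy]-4-oxohept-5-ynoate, via lithium acetylide 10 (not isolated)
Conditions: 9, n-BuLi, THF, −78 °C; then 8, −78 °C; aq. NH4Cl
Reagents that add atoms: none
Why: Weinreb ketone synthesis: the chelated tetrahedral adduct survives until work-up, so the acetylide should add once, and the tert-butyl ester is inert at −78 °C.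

Step 5
Reactants: 11 tert-butyl (3S)-3-(but-2-yn-1-yl)-7-[(4-methoxyphenyl)methoxy]-4-oxohept-5-ynoate
Product: 12 tert-butyl (3S,5Z)-3-(but-2-yn-1-yl)-7-[(4-methoxyphenyl)methoxy]-4-oxo-6-(4,4,5,5-tetramethyl-1,3,2-dioxaborolan-2-yl)hept-5-enoate
Conditions: CuCl (5 mol%), Xantphos (5 mol%), NaOt-Bu (10 mol%), B2pin2, MeOH (2 equiv), THF, 0 °C to rt
Reagents that add atoms: bis(pinacolato)diboron (CC1(C)OB(OC1(C)C)B1OC(C)(C)C(C)(C)O1)
Why: Copper-catalysed conjugate borylation of an ynone: the boryl–copper species adds syn across the carbonyl-activated triple bond only (the but-2-ynyl group is not activated), boron goes to the β-carbon C1 and methanol protonates C5, which should give the (Z)-alkene with Bpin trans and CH2OPMB cis to the carbonyl carbon C6.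

Step 6
Reactants: 12 tert-butyl (3S,5Z)-3-(but-2-yn-1-yl)-7-[(4-methoxyphenyl)methoxy]-4-oxo-6-(4,4,5,5-tetramethyl-1,3,2-dioxaborolan-2-yl)hept-5-enoate
Product: 13 tert-butyl (3S,4R,5Z)-3-(but-2-yn-1-yl)-4-hydroxy-7-[(4-methoxyphenyl)methoxy]-6-(4,4,5,5-tetramethyl-1,3,2-dioxaborolan-2-yl)hept-5-enoate
Conditions: (S)-2-methyl-CBS-oxazaborolidine (20 mol%), catecholborane, PhMe, −78 °C
Reagents that add atoms: none
Why: Corey–Bakshi–Shibata reduction: with the alkenyl group as the large substituent the (S)-oxazaborolidine should deliver hydride to give the (4R)-allylic alcohol (C6) under reagent control, and at −78 °C catecholborane should touch neither the alkyne nor the boronic ester.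

Step 7
Reactants: 13 tert-butyl (3S,4R,5Z)-3-(but-2-yn-1-yl)-4-hydroxy-7-[(4-methoxyphenyl)methoxy]-6-(4,4,5,5-tetramethyl-1,3,2-dioxaborolan-2-yl)hept-5-enoate
Product: 15 tert-butyl 2-[(1S,4S,5R)-4-{[(4-methoxyphenyl)methoxy]methyl}-5-methyl-6-oxo-4-(4,4,5,5-tetramethyl-1,3,2-dioxaborolan-2-yl)cyclohept-2-en-1-yl]acetate, via (Z)-ethylidene oxolane 14 (not isolated)
Conditions: (Ph3P)AuNTf2 (5 mol%), PhMe, rt; then Et3N (2 equiv), 160 °C (sealed tube)
Reagents that add atoms: none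
Why: Monovalent gold activates the C9≡C10 triple bond for anti attack of the C6 hydroxyl in the 5-exo-dig mode, which closes the temporary oxolane as its (Z)-ethylidene enol ether 14, and on heating this allyl vinyl ether undergoes a [3,3]-sigmatropic (Claisen) shift that makes C10–C1, breaks C6–O and thereby closes the seven-membered ring as a ring expansion of the oxolane into the cyclohept-4-enone. The closest known reaction type is the tandem alkynol cycloisomerization–Claisen ring expansion of 2-alkylidene-5-vinyl tetrahydrofurans to cyclohept-4-enones. Because C9, O and C6 are held in the oxolane and the new C5=C6 bond must be cis within the ring, only the chair-like bicyclic transition state is open (the boat would give a trans-cycloheptene), so the outcome follows from the two alkene geometries and the C6 configuration. C1 is set by suprafacial delivery across the (Z)-alkenylboronate (CH2OPMB inside and Bpin outside) from the face fixed by the (R)-C6–O bond, C10 by the (Z) geometry of the enol ether, and both are related to the untouched C7 through the trans-2,3-disubstituted oxolane. The step needs hydroxyl attack (5-exo) to win over 6-endo closure and over gold-triggered enyne cyclization, which the electron-poor boryl alkene and the proximity of the hydroxyl should secure, and Et3N is added before heating so that no acid moves the exocyclic double bond into the ring.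

Step 8
Reactants: 15 tert-butyl 2-[(1S,4S,5R)-4-{[(4-methoxyphenyl)methoxy]methyl}-5-methyl-6-oxo-4-(4,4,5,5-tetramethyl-1,3,2-dioxaborolan-2-yl)cyclohept-2-en-1-yl]acetate
Product: 16 tert-butyl 2-[(1S,4R,5R)-4-hydroxy-4-{[(4-methoxyphenyl)methoxy]methyl}-5-methyl-6-oxocyclohept-2-en-1-yl]acetate
Conditions: NaBO3·4H2O, THF/H2O (1:1), 0 °C to rt
Reagents that add atoms: sodium perborate ([Na+].[O-]OB=O)
Why: Perborate oxidation of the tertiary allylic boronic ester proceeds by 1,2-migration of carbon from boron to oxygen with retention at C1 and without allylic transposition, so the Bpin placeholder should be replaced by the C1 hydroxyl on the same face.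

Step 9
Reactants: 16 tert-butyl 2-[(1S,4R,5R)-4-hydroxy-4-{[(4-methoxyphenyl)methoxy]methyl}-5-methyl-6-oxocyclohept-2-en-1-yl]acetate
Product: 17 tert-butyl 2-[(1S,4R,5S,6R)-4,6-dihydroxy-4-{[(4-methoxyphenyl)methoxy]methyl}-5-methylcyclohept-2-en-1-yl]acetate
Conditions: Me4NBH(OAc)3, MeCN/AcOH (1:1), −30 °C
Reagents that add atoms: none
Why: Evans–Saksena reduction: the C1 hydroxyl exchanges onto the triacetoxyborohydride and delivers hydride intramolecularly to its own face of the C9 carbonyl, which should give the 1,3-anti diol, that is (9R) with the hydroxyl trans to the C10 methyl group.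

Step 10
Reactants: 17 tert-butyl 2-[(1S,4R,5S,6R)-4,6-dihydroxy-4-{[(4-methoxyphenyl)methoxy]methyl}-5-methylcyclohept-2-en-1-yl]acetate
Product: 18 tert-butyl 2-[(1S,4R,5S,6R)-4-{[(4-methoxyphenyl)methoxy]methyl}-5-methyl-4,6-bis(triethylsilyloxy)cyclohept-2-en-1-yl]acetate
Conditions: TESOTf, 2,6-lutidine, CH2Cl2, −78 to 0 °C
Reagents that add atoms: triethylsilyl trifluoromethanesulfonate (CC[Si](CC)(CC)OS(=O)(=O)C(F)(F)F)
Why: Silylation with a silyl triflate and 2,6-lutidine should cap both the secondary and the hindered tertiary hydroxyl without touching any stereocenter.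

Step 11
Reactants: 18 tert-butyl 2-[(1S,4R,5S,6R)-4-{[(4-methoxyphenyl)methoxy]methyl}-5-methyl-4,6-bis(triethylsilyloxy)cyclohept-2-en-1-yl]acetate
Product: 22 tert-butyl 2-[(1R,4R,5S,6R)-4-{[(4-methoxyphenyl)methoxy]methyl}-5-methyl-4,6-bis(triethylsilyloxy)cyclohept-2-en-1-yl]prop-2-enoate, via lithium enolate 19 (not isolated), via Mannich base 20 (not isolated), via trimethylammonium iodide 21 (not isolated)
Conditions: LDA, THF, −78 °C; Me2N=CH2+ I−, −78 °C to rt; then MeI, MeOH, rt; then DBU, CH2Cl2, rt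
Reagents that add atoms: N,N-dimethylmethyleneiminium iodide, Eschenmoser's salt (C=[N+](C)C.[I-])
Why: α-Methylenation by Mannich reaction of the ester enolate with Eschenmoser's salt, N-methylation and Hofmann-type elimination should be site-selective because the CH2 next to the tert-butyl ester is the only acidic position left.

Step 12
Reactants: 22 tert-butyl 2-[(1R,4R,5S,6R)-4-{[(4-methoxyphenyl)methoxy]methyl}-5-methyl-4,6-bis(triethylsilyloxy)cyclohept-2-en-1-yl]prop-2-enoate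
Product: 23 tert-butyl 2-[(1R,4R,5S,6R)-4-(hydroxymethyl)-5-methyl-4,6-bis(triethylsilyloxy)cyclohept-2-en-1-yl]prop-2-enoate
Conditions: DDQ, CH2Cl2/pH 7 buffer (10:1), 0 °C
Reagents that add atoms: none
Why: Oxidative PMB ether cleavage with DDQ (single-electron oxidation of the electron-rich benzyl ether, hydrolysis of the oxocarbenium ion) should free the C2 hydroxyl while silyl ethers, acrylate and ring alkene stay intact.

Step 13
Reactants: 23 tert-butyl 2-[(1R,4R,5S,6R)-4-(hydroxymethyl)-5-methyl-4,6-bis(triethylsilyloxy)cyclohept-2-en-1-yl]prop-2-enoate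
Product: 25 (3aS,5R,6S,7R,8S,8aR)-8-hydroxy-7-(hydroxymethyl)-6-methyl-3-methylidene-5,7-bis(triethylsilyloxy)octahydro-2H-cyclohepta[b]furan-2-one, via β-epoxide 24 (not isolated)
Conditions: VO(acac)2 (10 mol%), t-BuOOH, CH2Cl2, 0 °C to rt; then CSA (20 mol%), rt
Reagents that add atoms: tert-butyl hydroperoxide (CC(C)(C)OO)
Why: Vanadium-catalysed epoxidation directed by the homoallylic C2 hydroxyl should deliver oxygen to the C5=C6 face syn to CH2OH (also the face away from the C7 side chain and the C1 silyloxy group), and acid then triggers 5-exo opening at C6 by the ester carbonyl from the opposite face with loss of isobutene, which sets (6R) in the cis-fused α-methylene γ-lactone and leaves the (5S) hydroxyl.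

Step 14
Reactants: 25 (3aS,5R,6S,7R,8S,8aR)-8-hydroxy-7-(hydroxymethyl)-6-methyl-3-methylidene-5,7-bis(triethylsilyloxy)octahydro-2H-cyclohepta[b]furan-2-one
Product: 26 (3aS,5R,6S,7S,8S,8aR)-8-hydroxy-6-methyl-3-methylidene-2-oxo-5,7-bis(triethylsilyloxy)octahydro-2H-cyclohepta[b]furan-7-carbaldehyde
Conditions: TEMPO (10 mol%), PhI(OAc)2, CH2Cl2, rt
Reagents that add atoms: none
Why: TEMPO/PhI(OAc)2 oxidation is selective for primary over hindered secondary alcohols and the resulting aldehyde has no α-hydrogen, so the C5 hydroxyl and the C1 center should be unaffected.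

Step 15
Reactants: 26 (3aS,5R,6S,7S,8S,8aR)-8-hydroxy-6-methyl-3-methylidene-2-oxo-5,7-bis(triethylsilyloxy)octahydro-2H-cyclohepta[b]furan-7-carbaldehyde; 27 (E)-1-bromoprop-1-ene
Product: 29 (3aS,5R,6S,7R,8S,8aR)-8-hydroxy-7-[(2E)-1-hydroxybut-2-en-1-yl]-6-methyl-3-methylidene-5,7-bis(triethylsilyloxy)octahydro-2H-cyclohepta[b]furan-2-one (both carbinol epimers), via (E)-prop-1-enylchromium dichloride 28 (not isolated)
Conditions: CrCl2 (4 equiv), NiCl2 (2 mol%), DMF, rt
Reagents that add atoms: none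
Why: Nozaki–Hiyama–Kishi reaction: the alkenylchromium species formed with retention of the (E) geometry should add to the aldehyde only (lactone, acrylate unit and free hydroxyl are tolerated); the new carbinol center forms as a mixture and is removed in step 16.

Step 16
Reactants: 29 (3aS,5R,6S,7R,8S,8aR)-8-hydroxy-7-[(2E)-1-hydroxybut-2-en-1-yl]-6-methyl-3-methylidene-5,7-bis(triethylsilyloxy)octahydro-2H-cyclohepta[b]furan-2-one
Product: 30 (3aS,5R,6S,7S,8S,8aR)-7-[(2E)-but-2-enoyl]-8-hydroxy-6-methyl-3-methylidene-5,7-bis(triethylsilyloxy)octahydro-2H-cyclohepta[b]furan-2-one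
Conditions: MnO2 (activated, excess), CH2Cl2, rt
Reagents that add atoms: none
Why: MnO2 oxidizes allylic alcohols selectively, so the (E)-enone should form while the saturated C5 hydroxyl remains.

Step 17
Reactants: 30 (3aS,5R,6S,7S,8S,8aR)-7-[(2E)-but-2-enoyl]-8-hydroxy-6-methyl-3-methylidene-5,7-bis(triethylsilyloxy)octahydro-2H-cyclohepta[b]furan-2-one; 31 (2Z)-2-methylbut-2-enoic acid (angelic acid)
Product: 33 (3aS,5R,6S,7S,8S,8aR)-7-[(2E)-but-2-enoyl]-6-methyl-3-methylidene-2-oxo-5,7-bis(triethylsilyloxy)octahydro-2H-cyclohepta[b]furan-8-yl (2Z)-2-methylbut-2-enoate, via angelic 2,4,6-trichlorobenzoic anhydride 32 (not isolated)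
Conditions: 31, 2,4,6-trichlorobenzoyl chloride, Et3N, PhMe, rt; then 30, 80 °C
Reagents that add atoms: none
Why: Yamaguchi esterification through the mixed 2,4,6-trichlorobenzoic anhydride is the standard way to acylate hindered secondary alcohols with angelic acid without Z to E isomerization, and the C5 hydroxyl is the only free hydroxyl.

Step 18
Reactants: 33 (3aS,5R,6S,7S,8S,8aR)-7-[(2E)-but-2-enoyl]-6-methyl-3-methylidene-2-oxo-5,7-bis(triethylsilyloxy)octahydro-2H-cyclohepta[b]furan-8-yl (2Z)-2-methylbut-2-enoate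
Product: 34 (3aS,5R,6S,7S,8S,8aR)-7-[(2E)-but-2-enoyl]-5,7-dihydroxy-6-methyl-3-methylidene-2-oxooctahydro-2H-cyclohepta[b]furan-8-yl (2Z)-2-methylbut-2-enoate (CNP0149130.1)
Conditions: HF·pyridine, pyridine, THF, 0 °C to rt
Reagents that add atoms: none
Why: Fluoride cleavage of both triethylsilyl ethers with buffered HF·pyridine should leave the α-methylene lactone, enone, angelate and tertiary α-ketol untouched and gives the target with all six stereocenters as set.

**Compound list**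

1 | (4S)-4-benzyl-1,3-oxazolidin-2-one | O=C1N[C@@H](Cc2ccccc2)CO1 | starting material
2 | 4-tert-butoxy-4-oxobutanoic acid (mono-tert-butyl succinate) | CC(C)(C)OC(=O)CCC(=O)O | starting material
3 | 4-tert-butoxy-4-oxobutanoic pivalic anhydride | CC(C)(C)OC(=O)CCC(=O)OC(=O)C(C)(C)C | intermediate
4 | tert-butyl 4-[(4S)-4-benzyl-2-oxo-1,3-oxazolidin-3-yl]-4-oxobutanoate | CC(C)(C)OC(=O)CCC(=O)N1[C@@H](Cc2ccccc2)COC1=O | intermediate
5 | 1-bromobut-2-yne | CC#CCBr | starting material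
6 | sodium (Z)-enolate of 4 | [Na+].[O-]/C(=C\CC(=O)OC(C)(C)C)N1[C@@H](Cc2ccccc2)COC1=O | intermediate
7 | tert-butyl (3S)-3-[(4S)-4-benzyl-2-oxo-1,3-oxazolidine-3-carbonyl]hept-5-ynoate | CC#CC[C@@H](CC(=O)OC(C)(C)C)C(=O)N1[C@@H](Cc2ccccc2)COC1=O | intermediate
8 | tert-butyl (3S)-3-[methoxy(methyl)carbamoyl]hept-5-ynoate | CC#CC[C@@H](CC(=O)OC(C)(C)C)C(=O)N(C)OC | intermediate
9 | 1-methoxy-4-[(prop-2-yn-1-yloxy)methyl]benzene (PMB propargyl ether) | C#CCOCc1ccc(OC)cc1 | starting material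
10 | lithium acetylide of 9 | [Li+].[C-]#CCOCc1ccc(OC)cc1 | intermediate
11 | tert-butyl (3S)-3-(but-2-yn-1-yl)-7-[(4-methoxyphenyl)methoxy]-4-oxohept-5-ynoate | CC#CC[C@@H](CC(=O)OC(C)(C)C)C(=O)C#CCOCc1ccc(OC)cc1 | intermediate
12 | tert-butyl (3S,5Z)-3-(but-2-yn-1-yl)-7-[(4-methoxyphenyl)methoxy]-4-oxo-6-(4,4,5,5-tetramethyl-1,3,2-dioxaborolan-2-yl)hept-5-enoate | CC#CC[C@@H](CC(=O)OC(C)(C)C)C(=O)/C=C(\COCc1ccc(OC)cc1)B1OC(C)(C)C(C)(C)O1 | intermediate
13 | tert-butyl (3S,4R,5Z)-3-(but-2-yn-1-yl)-4-hydroxy-7-[(4-methoxyphenyl)methoxy]-6-(4,4,5,5-tetramethyl-1,3,2-dioxaborolan-2-yl)hept-5-enoate | CC#CC[C@@H](CC(=O)OC(C)(C)C)[C@@H](O)/C=C(\COCc1ccc(OC)cc1)B1OC(C)(C)C(C)(C)O1 | intermediate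
14 | tert-butyl 2-[(2R,3S,5Z)-5-ethylidene-2-[(1Z)-3-[(4-methoxyphenyl)methoxy]-2-(4,4,5,5-tetramethyl-1,3,2-dioxaborolan-2-yl)prop-1-en-1-yl]oxolan-3-yl]acetate | C/C=C1/C[C@@H](CC(=O)OC(C)(C)C)[C@@H](O1)/C=C(\COCc1ccc(OC)cc1)B1OC(C)(C)C(C)(C)O1 | intermediate
15 | tert-butyl 2-[(1S,4S,5R)-4-{[(4-methoxyphenyl)methoxy]methyl}-5-methyl-6-oxo-4-(4,4,5,5-tetramethyl-1,3,2-dioxaborolan-2-yl)cyclohept-2-en-1-yl]acetate | [C@@]1(B2OC(C)(C)C(C)(C)O2)(COCc2ccc(OC)cc2)C=C[C@H](CC(=O)OC(C)(C)C)CC(=O)[C@@H]1C | intermediate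
16 | tert-butyl 2-[(1S,4R,5R)-4-hydroxy-4-{[(4-methoxyphenyl)methoxy]methyl}-5-methyl-6-oxocyclohept-2-en-1-yl]acetate | [C@@]1(O)(COCc2ccc(OC)cc2)C=C[C@H](CC(=O)OC(C)(C)C)CC(=O)[C@@H]1C | intermediate
17 | tert-butyl 2-[(1S,4R,5S,6R)-4,6-dihydroxy-4-{[(4-methoxyphenyl)methoxy]methyl}-5-methylcyclohept-2-en-1-yl]acetate | [C@@]1(O)(COCc2ccc(OC)cc2)C=C[C@H](CC(=O)OC(C)(C)C)C[C@@H](O)[C@@H]1C | intermediate
18 | tert-butyl 2-[(1S,4R,5S,6R)-4-{[(4-methoxyphenyl)methoxy]methyl}-5-methyl-4,6-bis(triethylsilyloxy)cyclohept-2-en-1-yl]acetate | [C@@]1(O[Si](CC)(CC)CC)(COCc2ccc(OC)cc2)C=C[C@H](CC(=O)OC(C)(C)C)C[C@@H](O[Si](CC)(CC)CC)[C@@H]1C | intermediate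
19 | lithium enolate of 18 (ester enolate at the CH2 next to the tert-butyl ester) | [C@@]1(O[Si](CC)(CC)CC)(COCc2ccc(OC)cc2)C=C[C@H](C=C([O-])OC(C)(C)C)C[C@@H](O[Si](CC)(CC)CC)[C@@H]1C.[Li+] | intermediate
20 | Mannich base: 18 carrying CH2NMe2 on the carbon next to the tert-butyl ester (both epimers at that carbon) | [C@@]1(O[Si](CC)(CC)CC)(COCc2ccc(OC)cc2)C=C[C@H](C(CN(C)C)C(=O)OC(C)(C)C)C[C@@H](O[Si](CC)(CC)CC)[C@@H]1C | intermediate
21 | trimethylammonium iodide of 20 | [C@@]1(O[Si](CC)(CC)CC)(COCc2ccc(OC)cc2)C=C[C@H](C(C[N+](C)(C)C)C(=O)OC(C)(C)C)C[C@@H](O[Si](CC)(CC)CC)[C@@H]1C.[I-] | intermediate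
22 | tert-butyl 2-[(1R,4R,5S,6R)-4-{[(4-methoxyphenyl)methoxy]methyl}-5-methyl-4,6-bis(triethylsilyloxy)cyclohept-2-en-1-yl]prop-2-enoate | [C@@]1(O[Si](CC)(CC)CC)(COCc2ccc(OC)cc2)C=C[C@H](C(=C)C(=O)OC(C)(C)C)C[C@@H](O[Si](CC)(CC)CC)[C@@H]1C | intermediate
23 | tert-butyl 2-[(1R,4R,5S,6R)-4-(hydroxymethyl)-5-methyl-4,6-bis(triethylsilyloxy)cyclohept-2-en-1-yl]prop-2-enoate | [C@@]1(O[Si](CC)(CC)CC)(CO)C=C[C@H](C(=C)C(=O)OC(C)(C)C)C[C@@H](O[Si](CC)(CC)CC)[C@@H]1C | intermediate
24 | β-epoxide of 23 (oxirane across the ring double bond on the face of the CH2OH group) | [C@@]1(O[Si](CC)(CC)CC)(CO)[C@H]2O[C@H]2[C@H](C(=C)C(=O)OC(C)(C)C)C[C@@H](O[Si](CC)(CC)CC)[C@@H]1C | intermediate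
25 | (3aS,5R,6S,7R,8S,8aR)-8-hydroxy-7-(hydroxymethyl)-6-methyl-3-methylidene-5,7-bis(triethylsilyloxy)octahydro-2H-cyclohepta[b]furan-2-one | C=C1C(=O)O[C@@H]2[C@H]1C[C@@H](O[Si](CC)(CC)CC)[C@H](C)[C@@](O[Si](CC)(CC)CC)(CO)[C@H]2O | intermediate
26 | (3aS,5R,6S,7S,8S,8aR)-8-hydroxy-6-methyl-3-methylidene-2-oxo-5,7-bis(triethylsilyloxy)octahydro-2H-cyclohepta[b]furan-7-carbaldehyde | C=C1C(=O)O[C@@H]2[C@H]1C[C@@H](O[Si](CC)(CC)CC)[C@H](C)[C@@](O[Si](CC)(CC)CC)(C=O)[C@H]2O | intermediate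
27 | (E)-1-bromoprop-1-ene | C/C=C/Br | starting material
28 | (E)-prop-1-enylchromium dichloride | C/C=C/[Cr](Cl)Cl | intermediate
29 | (3aS,5R,6S,7R,8S,8aR)-8-hydroxy-7-[(2E)-1-hydroxybut-2-en-1-yl]-6-methyl-3-methylidene-5,7-bis(triethylsilyloxy)octahydro-2H-cyclohepta[b]furan-2-one (both carbinol epimers) | C=C1C(=O)O[C@@H]2[C@H]1C[C@@H](O[Si](CC)(CC)CC)[C@H](C)[C@@](O[Si](CC)(CC)CC)(C(O)/C=C/C)[C@H]2O | intermediate
30 | (3aS,5R,6S,7S,8S,8aR)-7-[(2E)-but-2-enoyl]-8-hydroxy-6-methyl-3-methylidene-5,7-bis(triethylsilyloxy)octahydro-2H-cyclohepta[b]furan-2-one | C=C1C(=O)O[C@@H]2[C@H]1C[C@@H](O[Si](CC)(CC)CC)[C@H](C)[C@@](O[Si](CC)(CC)CC)(C(=O)/C=C/C)[C@H]2O | intermediate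
31 | (2Z)-2-methylbut-2-enoic acid (angelic acid) | C/C=C(/C)C(=O)O | starting material
32 | angelic 2,4,6-trichlorobenzoic anhydride | C/C=C(/C)C(=O)OC(=O)c1c(Cl)cc(Cl)cc1Cl | intermediate
33 | (3aS,5R,6S,7S,8S,8aR)-7-[(2E)-but-2-enoyl]-6-methyl-3-methylidene-2-oxo-5,7-bis(triethylsilyloxy)octahydro-2H-cyclohepta[b]furan-8-yl (2Z)-2-methylbut-2-enoate | C=C1C(=O)O[C@@H]2[C@H]1C[C@@H](O[Si](CC)(CC)CC)[C@H](C)[C@@](O[Si](CC)(CC)CC)(C(=O)/C=C/C)[C@H]2OC(=O)/C(C)=C\C | intermediate
34 | (3aS,5R,6S,7S,8S,8aR)-7-[(2E)-but-2-enoyl]-5,7-dihydroxy-6-methyl-3-methylidene-2-oxooctahydro-2H-cyclohepta[b]furan-8-yl (2Z)-2-methylbut-2-enoate (CNP0149130.1) | C=C1C(=O)O[C@@H]2[C@H]1C[C@@H](O)[C@H](C)[C@@](O)(C(=O)/C=C/C)[C@H]2OC(=O)/C(C)=C\C | target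

**Count and risks**

Total step count: 18. Longest linear sequence: 18 steps (2 to 34).

Steps most likely to fail:

Step 7. The ether-forming stage may go astray through 6-endo closure or gold-triggered enyne cyclization, residual acid may move the exocyclic double bond into the ring before the shift, and the [3,3] shift at the crowded terminus may be slow enough for the tert-butyl ester to lose isobutene. Fallback: the fallback sets out from 13 and forms the enol ether by an electrophile-induced cyclization instead of π-acid catalysis. Anti iodo-etherification (I2, NaHCO3, MeCN, 0 °C) should give tert-butyl 2-[(2R,3S,5E)-5-(1-iodoethylidene)-2-[(1Z)-3-[(4-methoxyphenyl)methoxy]-2-(4,4,5,5-tetramethyl-1,3,2-dioxaborolan-2-yl)prop-1-en-1-yl]oxolan-3-yl]acetate F1. Reduction of the alkenyl iodide with retention (Pd(PPh3)4, Bu3SnH, THF, rt) comes back to the route at 14, now isolated and purified, which is heated in PhMe with Et3N to give 15.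

Step 6. Hydride delivery may show poor or reversed facial selectivity because the two carbonyl substituents are of similar size, and conjugate reduction may compete. Fallback: the fallback sets out from 12 with an unselective Luche reduction (NaBH4, CeCl3·7H2O, MeOH, −78 °C), which gives 13 together with its carbinol epimer tert-butyl (3S,4S,5Z)-3-(but-2-yn-1-yl)-4-hydroxy-7-[(4-methoxyphenyl)methoxy]-6-(4,4,5,5-tetramethyl-1,3,2-dioxaborolan-2-yl)hept-5-enoate F2. After separation, F2 is inverted by Mitsunobu reaction (4-nitrobenzoic acid, PPh3, DIAD) to tert-butyl (3S,4R,5Z)-3-(but-2-yn-1-yl)-7-[(4-methoxyphenyl)methoxy]-4-[(4-nitrobenzoyl)oxy]-6-(4,4,5,5-tetramethyl-1,3,2-dioxaborolan-2-yl)hept-5-enoate F3. Mild methanolysis (K2CO3, MeOH, 0 °C) comes back to the route at 13.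

Step 17. Acylation of the hindered C5 hydroxyl may be slow, base may open the β-hydroxy ketone by retro-aldol cleavage, and the angelate may isomerize to the tiglate. Fallback: the fallback sets out from 26 and acylates before the ketone exists. The same mixed-anhydride acylation should give (3aS,5R,6S,7S,8S,8aR)-7-formyl-6-methyl-3-methylidene-2-oxo-5,7-bis(triethylsilyloxy)octahydro-2H-cyclohepta[b]furan-8-yl (2Z)-2-methylbut-2-enoate F4. Nozaki–Hiyama–Kishi addition of 27 then gives (3aS,5R,6S,7R,8S,8aR)-7-[(2E)-1-hydroxybut-2-en-1-yl]-6-methyl-3-methylidene-2-oxo-5,7-bis(triethylsilyloxy)octahydro-2H-cyclohepta[b]furan-8-yl (2Z)-2-methylbut-2-enoate F5 (both carbinol epimers). Dess–Martin oxidation comes back to the route at 33.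

**Further compounds**

F1 | step 7 | tert-butyl 2-[(2R,3S,5E)-5-(1-iodoethylidene)-2-[(1Z)-3-[(4-methoxyphenyl)methoxy]-2-(4,4,5,5-tetramethyl-1,3,2-dioxaborolan-2-yl)prop-1-en-1-yl]oxolan-3-yl]acetate | C/C(I)=C1/C[C@@H](CC(=O)OC(C)(C)C)[C@@H](O1)/C=C(\COCc1ccc(OC)cc1)B1OC(C)(C)C(C)(C)O1
F2 | step 6 | tert-butyl (3S,4S,5Z)-3-(but-2-yn-1-yl)-4-hydroxy-7-[(4-methoxyphenyl)methoxy]-6-(4,4,5,5-tetramethyl-1,3,2-dioxaborolan-2-yl)hept-5-enoate | CC#CC[C@@H](CC(=O)OC(C)(C)C)[C@H](O)/C=C(\COCc1ccc(OC)cc1)B1OC(C)(C)C(C)(C)O1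
F3 | step 6 | tert-butyl (3S,4R,5Z)-3-(but-2-yn-1-yl)-7-[(4-methoxyphenyl)methoxy]-4-[(4-nitrobenzoyl)oxy]-6-(4,4,5,5-tetramethyl-1,3,2-dioxaborolan-2-yl)hept-5-enoate | CC#CC[C@@H](CC(=O)OC(C)(C)C)[C@@H](OC(=O)c1ccc(cc1)[N+](=O)[O-])/C=C(\COCc1ccc(OC)cc1)B1OC(C)(C)C(C)(C)O1
F4 | step 17 | (3aS,5R,6S,7S,8S,8aR)-7-formyl-6-methyl-3-methylidene-2-oxo-5,7-bis(triethylsilyloxy)octahydro-2H-cyclohepta[b]furan-8-yl (2Z)-2-methylbut-2-enoate | C=C1C(=O)O[C@@H]2[C@H]1C[C@@H](O[Si](CC)(CC)CC)[C@H](C)[C@@](O[Si](CC)(CC)CC)(C=O)[C@H]2OC(=O)/C(C)=C\C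
F5 | step 17 | (3aS,5R,6S,7R,8S,8aR)-7-[(2E)-1-hydroxybut-2-en-1-yl]-6-methyl-3-methylidene-2-oxo-5,7-bis(triethylsilyloxy)octahydro-2H-cyclohepta[b]furan-8-yl (2Z)-2-methylbut-2-enoate (both carbinol epimers) | C=C1C(=O)O[C@@H]2[C@H]1C[C@@H](O[Si](CC)(CC)CC)[C@H](C)[C@@](O[Si](CC)(CC)CC)(C(O)/C=C/C)[C@H]2OC(=O)/C(C)=C\C
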